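Conneotricone is opened at the diaryl ether between rings A and B, and ring A is then dissolved. Ring A (C1′ methyl, C2′ H, C3′ OH, C4′ carboxyl, C5′ O, C6′ acyl carbon) carries the alternating oxygens of an orsellinate-type tetraketide whose acyl carbon is esterified to the B1 oxygen of ring B. The key step exploits this: a diketo-dioxinone bearing the C4′ benzyl ester is heated with the ring-B bromophenol, the released acylketene acylates the doubly flanked B1 hydroxyl, and amine base folds the chain (C6′ onto the C1′ ketone) into the hexasubstituted arene. The precursor is a dioxinone-masked triketo acid; its partner is a bromophthalide whose B2 and B3 oxygens share one acetonide.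

Key step: step 9

Remark (labels): ring A carbons carry primed locants, from C1′ (bearing CH3) to C6′ (bearing the ester carbonyl). Ring B runs B1 (C–O of the depside ester), B2 (C–CH2OH), B3 (C–OH), B4 (C bearing the lactone C=O), B5 (C bearing the lactone CH2), B6 (C–O of the aryl ether). Phthalide positions (C3a–C7a, O5, O7) are used for the ring-B intermediates. Enolisable polycarbonyl compounds are drawn in the keto form, and the target has no stereocentre.

Remark (assumption): stabilised diketene is taken as purchasable and is distilled before use.

Remark (protecting groups): the B2 and B3 oxygens are held in one isopropylidene acetal. This leaves the B1 hydroxyl as the only hydroxyl of the ring-B partner, ties the B2 substituent back from it, and is removed by dilute acid at the end.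

Step 1
Reactants: 1 2,2,6-trimethyl-4H-1,3-dioxin-4-one; 2 benzyl chloroformate
Product: 3 benzyl 2-(2,2-dimethyl-4-oxo-4H-1,3-dioxin-6-yl)acetate
Conditions: LiN(SiMe3)2 (2.1 equiv), THF, −78 °C; 2 (1.0 equiv), −78 °C; 1 M HCl
Reagents that add atoms: none
Why: Vinylogous Claisen-type C-acylation: the lithium dienolate of 1 should be acylated at its γ-carbon by the chloroformate, the second equivalent of amide base ionising the more acidic product as it forms so that it is not acylated twice.

Step 2
Reactants: 3 benzyl 2-(2,2-dimethyl-4-oxo-4H-1,3-dioxin-6-yl)acetate; 4 diketene (4-methylideneoxetan-2-one)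
Product: 5 benzyl 2-(2,2-dimethyl-4-oxo-4H-1,3-dioxin-6-yl)-3,5-dioxohexanoate
Conditions: LiN(SiMe3)2 (1.05 equiv), THF, −78 °C; 4 (1.2 equiv), −78 → −20 °C; cold 1 M HCl; used promptly
Reagents that add atoms: none
Why: C-acetoacetylation of an active methylene compound with diketene: the stabilised enolate of 3 should open the β-lactone at its acyl carbon, and the product then rests as its unreactive tricarbonyl anion at low temperature until the cold acidic quench.

Step 3
Reactants: 6 methyl atratate (methyl 2,4-dihydroxy-3,6-dimethylbenzoate)
Product: 8 methyl 2,4-diacetoxy-5-bromo-3,6-dimethylbenzoate, via bromophenol 7 (not isolated)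
Conditions: NBS (1.0 equiv), MeCN, 0 °C; then Ac2O (4 equiv), pyridine, DMAP (cat.), 40 °C
Reagents that add atoms: N-bromosuccinimide O=C1CCC(=O)N1Br; acetic anhydride CC(=O)OC(C)=O
Why: Electrophilic aromatic bromination can only take the single free ring position C5, which both hydroxyls activate, and DMAP-catalysed acetylation in the same flask then masks the two phenols as electron-poor esters that tolerate the radical step.

Step 4
Reactants: 8 methyl 2,4-diacetoxy-5-bromo-3,6-dimethylbenzoate
Product: 9 methyl 2,4-diacetoxy-5-bromo-3,6-bis(bromomethyl)benzoate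
Conditions: NBS (2.2 equiv), AIBN (10 mol%), PhCF3, 90 °C
Reagents that add atoms: N-bromosuccinimide O=C1CCC(=O)N1Br
Why: Wohl–Ziegler bromination: the bromine-atom chain substitutes one hydrogen of each benzylic methyl, the aryl acetates carrying no abstractable hydrogens that compete and deactivating the ring toward ionic bromination.

Step 5
Reactants: 9 methyl 2,4-diacetoxy-5-bromo-3,6-bis(bromomethyl)benzoate
Product: 10 4-bromo-5,7-dihydroxy-6-(hydroxymethyl)-3H-isobenzofuran-1-one
Conditions: 1 M aq. H2SO4/1,4-dioxane (1:1), 90 °C
Reagents that add atoms: water O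
Why: Acid-promoted solvolysis: the bromomethyl group beside the ester should lactonise to the phthalide with loss of methanol, the other benzylic bromide and the two aryl acetates hydrolyse, and because the ring has no free position the benzylic cation can only be captured reversibly by oxygen nucleophiles.

Step 6
Reactants: 10 4-bromo-5,7-dihydroxy-6-(hydroxymethyl)-3H-isobenzofuran-1-one
Product: 11 4-bromo-7-hydroxy-6-(hydroxymethyl)-5-(prop-2-enyloxy)-3H-isobenzofuran-1-one
Conditions: allyl bromide (1.05 equiv), KHCO3 (1.2 equiv), DMF, rt
Reagents that add atoms: allyl bromide C=CCBr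
Why: Williamson ether synthesis: hydrogencarbonate should ionise only the O5 phenol, which is para to the lactone carbonyl and not hydrogen-bonded to it, the usual site of mono-alkylation in 2,4-dihydroxyaryl carbonyl compounds.

Step 7
Reactants: 11 4-bromo-7-hydroxy-6-(hydroxymethyl)-5-(prop-2-enyloxy)-3H-isobenzofuran-1-one
Product: 12 O5-allyl acetonide (4-bromo-5-(prop-2-enyloxy)phthalide whose O7 and C6–CH2–O are bridged by CMe2 in a fused 2,2-dimethyl-4H-1,3-dioxine ring)
Conditions: Me2C(OMe)2, PPTS (cat.), acetone, rt
Reagents that add atoms: 2,2-dimethoxypropane COC(C)(C)OC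
Why: Acid-catalysed transacetalisation: with O5 blocked, the hydroxymethyl group and the neighbouring O7 phenol are the only 1,3-related hydroxyls and should close the six-membered isopropylidene acetal.

Step 8
Reactants: 12 O5-allyl acetonide
Product: 13 ring-B phenol (4-bromo-5-hydroxyphthalide with the O7/C6–CH2–O isopropylidene acetal; free B1 hydroxyl and B6 bromide)
Conditions: Pd(PPh3)4 (3 mol%), morpholine (3 equiv), THF, rt
Reagents that add atoms: none
Why: Tsuji–Trost deallylation: zerovalent palladium ionises the aryl allyl ether to a π-allyl complex that morpholine intercepts, at a temperature at which the hindered aryl bromide should not undergo oxidative addition.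

Step 9
Reactants: 5 benzyl 2-(2,2-dimethyl-4-oxo-4H-1,3-dioxin-6-yl)-3,5-dioxohexanoate; 13 ring-B phenol
Product: 17 depside (O–B1 ester of 13 with 3-(benzyloxycarbonyl)-2,4-dihydroxy-6-methylbenzoic acid; B6 bromide retained), via acylketene 14 (not isolated), via triketo diester 15 (not isolated), via aldol adduct 16 (not isolated)
Conditions: 13 (1.0 equiv, 0.3 M), PhMe, 110 °C, 5 (2.0 equiv) added over 1 h; then Et3N (4 equiv), CH2Cl2, 0 °C → rt; pH 5 buffer
Reagents that add atoms: none
Why: Retro-[4+2] fragmentation of the dioxinone ring of 5 at 110 °C expels acetone and gives acylketene 14, to which the B1 hydroxyl of 13 adds (O–H addition assisted by the neighbouring acyl oxygen) to form aryl β-keto ester 15, so the depside C–O bond is made by a small, linear acylating agent before the acid part becomes a 2,6-disubstituted benzoate. The closest known reaction types are the thermolysis of diketo-dioxinones in the presence of alcohols with base-induced aromatisation to resorcylate esters, and the acetoacetylation of phenols by dioxinone-derived acetylketene. Ring A closes by a 6-exo-trig aldol addition of the doubly activated C6′ carbon (enolendo through the C5′ enol, enolexo through the ester enol, both allowed) onto the C1′ methyl ketone to give 16, and E1cB loss of water with enolisation at C3′ and C5′ delivers the arene; no stereocentre remains in 17. The step needs intermolecular capture of 14 to outrun lactonisation by its own chain enol and ketene dimerisation, which the high concentration of 13, the slow addition of excess 5 and the short heating time are meant to secure. It also needs the aldol fold in preference to Claisen attack of C2′ on the aryl ester or O-cyclisation to pyranones, which the higher electrophilicity of the methyl ketone, a mild non-nucleophilic amine in an aprotic solvent and the absence of acid should favour; the C4′ tricarbonyl methine is ionised first but cannot close a six-membered ring.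

Step 10
Reactants: 17 depside
Product: 18 depsidone benzyl ester acetonide (C5′–O–B6 ether closed; C4′ CO2Bn; B2/B3 isopropylidene acetal)
Conditions: CuI (50 mol%), N,N-dimethylglycine (1.0 equiv), Cs2CO3 (3 equiv), 1,4-dioxane (5 mM), 95 °C
Reagents that add atoms: none
Why: Intramolecular Ullmann-type C–O coupling: the copper phenoxide of the C5′ hydroxyl is held next to the B6 bromide by the ester, so oxidative addition and reductive elimination should close the seven-membered dioxepinone ring, while the C3′ hydroxyl cannot reach B6 and high dilution suppresses intermolecular etherification.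

Step 11
Reactants: 18 depsidone benzyl ester acetonide
Product: 19 depsidone acid acetonide (C4′ CO2H; B2/B3 isopropylidene acetal)
Conditions: H2 (1 atm), 10% Pd/C, EtOAc, rt
Reagents that add atoms: none
Why: Hydrogenolysis over palladium should cleave the unhindered benzyl ester quickly at 1 atm in a neutral solvent, conditions under which the lactone CH2–O and the acetal CH2–O on the hexasubstituted ring are expected to persist.

Step 12
Reactants: 19 depsidone acid acetonide
Product: 20 conneotricone
Conditions: 1 M aq. HCl/THF (1:4), rt
Reagents that add atoms: none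
Why: Acid-catalysed acetal hydrolysis: protonation of the mixed aryl alkyl ketal and loss of acetone should free the B3 phenol and the B2 hydroxymethyl group, while the aryl ester, the lactone and the diaryl ether are stable to dilute acid at room temperature.

Compound list
1 | 2,2,6-trimethyl-4H-1,3-dioxin-4-one | CC1=CC(=O)OC(C)(C)O1 | starting material
2 | benzyl chloroformate | O=C(Cl)OCc1ccccc1 | starting material
3 | benzyl 2-(2,2-dimethyl-4-oxo-4H-1,3-dioxin-6-yl)acetate | O=C(CC1=CC(=O)OC(C)(C)O1)OCc1ccccc1 | intermediate
4 | diketene (4-methylideneoxetan-2-one) | C=C1CC(=O)O1 | starting material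
5 | benzyl 2-(2,2-dimethyl-4-oxo-4H-1,3-dioxin-6-yl)-3,5-dioxohexanoate (key-step precursor) | CC(=O)CC(=O)C(C(=O)OCc1ccccc1)C1=CC(=O)OC(C)(C)O1 | intermediate
6 | methyl atratate (methyl 2,4-dihydroxy-3,6-dimethylbenzoate) | COC(=O)c1c(C)cc(O)c(C)c1O | starting material
7 | methyl 5-bromo-2,4-dihydroxy-3,6-dimethylbenzoate (bromophenol, not isolated) | COC(=O)c1c(C)c(Br)c(O)c(C)c1O | intermediate
8 | methyl 2,4-diacetoxy-5-bromo-3,6-dimethylbenzoate | COC(=O)c1c(C)c(Br)c(OC(C)=O)c(C)c1OC(C)=O | intermediate
9 | methyl 2,4-diacetoxy-5-bromo-3,6-bis(bromomethyl)benzoate | COC(=O)c1c(CBr)c(Br)c(OC(C)=O)c(CBr)c1OC(C)=O | intermediate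
10 | 4-bromo-5,7-dihydroxy-6-(hydroxymethyl)-3H-isobenzofuran-1-one | Oc1c(CO)c(O)c2c(c1Br)COC2=O | intermediate
11 | 4-bromo-7-hydroxy-6-(hydroxymethyl)-5-(prop-2-enyloxy)-3H-isobenzofuran-1-one | C=CCOc1c(CO)c(O)c2c(c1Br)COC2=O | intermediate
12 | O5-allyl acetonide: 4-bromo-5-(prop-2-enyloxy)phthalide with O7 and C6–CH2–O bridged by CMe2 | C=CCOc1c2c(c3c(c1Br)COC3=O)OC(C)(C)OC2 | intermediate
13 | ring-B phenol: 4-bromo-5-hydroxyphthalide with O7 and C6–CH2–O bridged by CMe2 | Oc1c2c(c3c(c1Br)COC3=O)OC(C)(C)OC2 | intermediate
14 | acylketene: benzyl 3,5-dioxo-2-(3-oxoprop-2-enoyl)hexanoate (not isolated) | CC(=O)CC(=O)C(C(=O)OCc1ccccc1)C(=O)C=C=O | intermediate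
15 | triketo diester: O–B1 aryl ester of 4-(benzyloxycarbonyl)-3,5,7-trioxooctanoic acid (not isolated) | CC(=O)CC(=O)C(C(=O)OCc1ccccc1)C(=O)CC(=O)Oc1c2c(c3c(c1Br)COC3=O)OC(C)(C)OC2 | intermediate
16 | aldol adduct: O–B1 aryl 3-(benzyloxycarbonyl)-6-hydroxy-6-methyl-2,4-dioxocyclohexane-1-carboxylate (transient mixture of diastereomers, not isolated) | CC1(O)CC(=O)C(C(=O)OCc2ccccc2)C(=O)C1C(=O)Oc1c2c(c3c(c1Br)COC3=O)OC(C)(C)OC2 | intermediate
17 | depside: O–B1 ester of 13 with 3-(benzyloxycarbonyl)-2,4-dihydroxy-6-methylbenzoic acid (key-step product) | Cc1cc(O)c(C(=O)OCc2ccccc2)c(O)c1C(=O)Oc1c2c(c3c(c1Br)COC3=O)OC(C)(C)OC2 | intermediate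
18 | depsidone benzyl ester acetonide | Cc1cc(O)c(C(=O)OCc5ccccc5)c2c1C(=O)Oc1c3c(c4c(c1O2)COC4=O)OC(C)(C)OC3 | intermediate
19 | depsidone acid acetonide | Cc1cc(O)c(C(=O)O)c2c1C(=O)Oc1c3c(c4c(c1O2)COC4=O)OC(C)(C)OC3 | intermediate
20 | conneotricone | Cc1cc(O)c(C(=O)O)c2c1C(=O)Oc1c(CO)c(O)c3c(c1O2)COC3=O | target

Total step count: 12. Longest linear sequence: 10 steps (steps 3 to 12, from methyl atratate 6).

Steps most likely to fail

Step 9. The acylketene may be consumed by lactonisation through its own chain enol or by dimerisation faster than the hindered B1 hydroxyl adds, and the open chain may fold in the Claisen sense with expulsion of the phenol. The fallback aromatises ring A before the ester bond is made. Setting out from 5, Et3N in CH2Cl2 at room temperature should close ring A by aldol attack of the dioxinone ring carbon (the future C6′) on the C1′ ketone and give benzyl 7-hydroxy-2,2,5-trimethyl-4-oxo-4H-1,3-benzodioxine-8-carboxylate F1, a stable acetonide-protected salicylate. Irradiation of F1 (300 nm, CH2Cl2, rt) with phenol 13 should expel acetone, generate the ortho-quinone ketene and acylate O–B1; this photochemical acylation by benzodioxinones is a known route to hindered salicylate esters. The fallback returns to the route at 17.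

Step 10. Oxidative addition of copper at the doubly ortho-substituted B6 bromide may be slow enough for protodebromination, intermolecular etherification or cleavage of the depside ester to take over. The fallback turns the halide into the nucleophilic partner. From 17, Miyaura borylation (B2pin2, PdCl2(dppf), KOAc, 1,4-dioxane, 90 °C) should give the B6 pinacol boronate of the depside F2. Intramolecular Chan–Lam coupling of the C5′ hydroxyl with the boronate (Cu(OAc)2, pyridine, 4 Å molecular sieves, CH2Cl2, air, rt) should then close the seven-membered ring oxidatively at room temperature and return to the route at 18.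

Step 2. The product anion may cyclise before the quench (lactonisation onto the benzyl ester or aldol closure onto the dioxinone), or diketene may oligomerise or acylate on oxygen. The fallback builds the chain two carbons at a time. From 3, C-acetylation (LiN(SiMe3)2, 2.1 equiv, THF, −78 °C; N-acetylimidazole) should give benzyl 2-(2,2-dimethyl-4-oxo-4H-1,3-dioxin-6-yl)-3-oxobutanoate F3. Its dianion (LiN(iPr)2, 2.3 equiv, THF, −78 °C) is then acylated at the terminal methyl by N-methoxy-N-methylacetamide. The tetrahedral adduct releases the 1,3-diketone only on acidic work-up, which returns to the route at 5.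

Further compounds
F1 | step 9 | benzyl 7-hydroxy-2,2,5-trimethyl-4-oxo-4H-1,3-benzodioxine-8-carboxylate | Cc1cc(O)c(C(=O)OCc2ccccc2)c2OC(C)(C)OC(=O)c12
F2 | step 10 | B6 pinacol boronate of depside 17 | Cc1cc(O)c(C(=O)OCc2ccccc2)c(O)c1C(=O)Oc1c2c(c3c(c1B4OC(C)(C)C(C)(C)O4)COC3=O)OC(C)(C)OC2
F3 | step 2 | benzyl 2-(2,2-dimethyl-4-oxo-4H-1,3-dioxin-6-yl)-3-oxobutanoate | CC(=O)C(C(=O)OCc1ccccc1)C1=CC(=O)OC(C)(C)O1
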